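**Retrosynthetic overview**

1. The target is fisetinidol-(4β→6)-leucofisetinidin. The lower C4 carbinol comes last, by NaBH4 reduction of a C4 ketone. The upper 3,4-cis pair comes from a 4-aryl-flav-3-ene by epoxidation anti to the C2 aryl group, then Pd hydrogenolysis of the benzylic C4–O bond with inversion; the lower 3-OH is installed in the same DMDO operation (Rubottom oxidation).
2. The interflavan bond C4(upper)–C6(lower) is made by Suzuki–Miyaura coupling of an upper enol triflate with a lower C6 boronate. Both partners come from one monomer, a 6-bromoflavanone 1,3-dithioketal (Br → H for the upper half, Br → Bpin for the lower half).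
3. Ring C of the monomer is built by a one-flask [3+3] anionic annulation: a dithiane anion at C4 on ring A opens (R)-3,4-bis(benzyloxy)styrene oxide at C3 (bond C3–C4), and the released O1 alkoxide displaces fluoride at C8a (bond O1–C8a).
4. Enabling feature: in ring C, O1–C2–C3 is a styrene-oxide pattern carried by ring B, and C4–C4a–C8a is a 2-fluorobenzaldehyde pattern of ring A. C4 at the carbonyl oxidation level, masked as a dithiane, is nucleophilic and quaternary (it holds O1 over C8a–F), and later supplies both the enol triflate and the lower C4 carbinol.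
5. Ring order: rings A and B are bought; ring C is formed once (key step) and used for both halves; the oxirane is a temporary ring removed by hydrogenolysis.

Key step: step 7

Remark: the SMILES is read as (2R,3S,4S)-fisetinidol (2,3-trans-3,4-cis) joined from C4 to C6 of (2R,3S,4R)-leucofisetinidin (2,3-trans-3,4-trans); flavanone-level compounds with the same spatial arrangement at C2 carry the descriptor 2S. Compounds 1 and 5 are taken as commercial.

Step 1
Reactants: 1 1-[3,4-bis(benzyloxy)phenyl]ethan-1-one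
Product: 2 2-bromo-1-[3,4-bis(benzyloxy)phenyl]ethan-1-one
Conditions: CuBr2 (2.1 equiv), EtOAc/CHCl3, reflux
Reagents that add atoms: copper dibromide CuBr2, [Cu+2].[Br-].[Br-]
Why: α-bromination of an aryl methyl ketone through its enol with CuBr2, which halogenates the side chain and should leave the benzyloxy-substituted ring untouched.

Step 2
Reactants: 2 2-bromo-1-[3,4-bis(benzyloxy)phenyl]ethan-1-one
Product: 3 (R)-1-[3,4-bis(benzyloxy)phenyl]-2-bromoethan-1-ol
Conditions: (R)-2-methyl-CBS-oxazaborolidine (10 mol %), BH3·SMe2, THF, 0 °C; MeOH quench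
Reagents that add atoms: none
Why: Corey–Bakshi–Shibata reduction, in which the aryl group is the large substituent in the oxazaborolidine–borane complex, so the (R)-catalyst should deliver hydride to the face that gives the (R)-bromohydrin (the usual acetophenone sense; the descriptor differs only because CH2Br outranks aryl).

Step 3
Reactants: 3 (R)-1-[3,4-bis(benzyloxy)phenyl]-2-bromoethan-1-ol
Product: 4 (R)-2-[3,4-bis(benzyloxy)phenyl]oxirane
Conditions: NaH, THF, 0 °C → rt; used promptly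
Reagents that add atoms: none
Why: intramolecular Williamson etherification (3-exo-tet) at the CH2Br carbon, which leaves the benzylic stereocentre untouched and avoids acid or nucleophilic solvent that would open the electron-rich styrene oxide.

Step 4
Reactants: 5 2-fluoro-4-hydroxybenzaldehyde
Product: 6 5-bromo-2-fluoro-4-hydroxybenzaldehyde
Conditions: Br2 (1.0 equiv), AcOH, 15 °C
Reagents that add atoms: bromine, BrBr
Why: electrophilic aromatic bromination directed ortho to the phenol, where C5 (para to fluorine, unhindered) should be preferred over C3 (flanked by F and OH).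

Step 5
Reactants: 6 5-bromo-2-fluoro-4-hydroxybenzaldehyde
Product: 7 4-(benzyloxy)-5-bromo-2-fluorobenzaldehyde
Conditions: BnBr, K2CO3, DMF, rt
Reagents that add atoms: benzyl bromide, BrCc1ccccc1
Why: Williamson ether synthesis on the phenoxide, which is much faster at room temperature than displacement of the aryl fluoride.

Step 6
Reactants: 7 4-(benzyloxy)-5-bromo-2-fluorobenzaldehyde
Product: 8 2-[4-(benzyloxy)-5-bromo-2-fluorophenyl]-1,3-dithiane
Conditions: propane-1,3-dithiol, BF3·OEt2 (10 mol %), CH2Cl2, 0 °C → rt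
Reagents that add atoms: propane-1,3-dithiol, SCCCS
Why: Lewis-acid-catalysed dithioacetalisation of the aldehyde, which turns the future C4 into an acyl-anion equivalent; the benzyl ether tolerates catalytic BF3 at this temperature.

Step 7
Reactants: 8 2-[4-(benzyloxy)-5-bromo-2-fluorophenyl]-1,3-dithiane; 4 (R)-2-[3,4-bis(benzyloxy)phenyl]oxirane
Product: 10 (2S)-7-(benzyloxy)-2-[3,4-bis(benzyloxy)phenyl]-6-bromo-2,3-dihydrospiro[chromene-4,2'-[1,3]dithiane], via lithium alkoxide 9 (not isolated)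
Conditions: LiN(iPr)2 (1.05 equiv), THF, −78 → −30 °C; then 4, −30 °C → rt; then DMPU, 65 °C
Reagents that add atoms: none
Why: Proposed new method: the dithiane carbanion of 8 (Corey–Seebach umpolung of the C4 aldehyde carbon) should open the strained oxirane 4 at its CH2 terminus by SN2 attack (bond C3–C4), and the benzylic lithium alkoxide 9 so released (the future O1) should then displace the ortho fluoride at C8a by intramolecular SNAr (bond O1–C8a), a formal [3+3] anionic annulation in one flask. The closest known reaction types are the opening of terminal aryl epoxides by 2-aryl-2-lithio-1,3-dithianes and the base-mediated cyclisation of 3-(2-fluoroaryl)propan-1-olates to chromans; their combination on a 2-(2-fluoroaryl)dithiane is the new element. Ring C closes as a six-membered ring by addition–elimination at the aromatic carbon C8a (Meisenheimer-type complex), helped by the quaternary gem-dithio C4 (Thorpe–Ingold effect), the para bromine, the dipolar cosolvent and LiF formation, while epoxide strain release drives the C–C bond formation. No new stereocentre is created: C2 is carried over unchanged from (R)-4 because neither its C–O nor its C–H bond is broken, and the dithioketal product has no carbonyl through which a flavanone could racemise by ring opening. The selectivities needed are attack at the unsubstituted epoxide carbon (sterics, no Lewis acid) and deprotonation of the dithiane C–H in preference to bromine–lithium exchange or ring metalation, which is why the amide base LiN(iPr)2 is used and not an alkyllithium.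

Step 8
Reactants: 10 (2S)-7-(benzyloxy)-2-[3,4-bis(benzyloxy)phenyl]-6-bromo-2,3-dihydrospiro[chromene-4,2'-[1,3]dithiane]
Product: 11 (2S)-7-(benzyloxy)-2-[3,4-bis(benzyloxy)phenyl]-2,3-dihydrospiro[chromene-4,2'-[1,3]dithiane]
Conditions: n-BuLi (1.1 equiv), THF, −78 °C; then MeOH
Reagents that add atoms: none
Why: bromine–lithium exchange followed by protonation removes the C6 handle from the half that becomes the upper unit; the masked ketone and the benzyl ethers should tolerate the aryllithium at −78 °C.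

Step 9
Reactants: 11 (2S)-7-(benzyloxy)-2-[3,4-bis(benzyloxy)phenyl]-2,3-dihydrospiro[chromene-4,2'-[1,3]dithiane]
Product: 12 (2S)-7-(benzyloxy)-2-[3,4-bis(benzyloxy)phenyl]-2,3-dihydro-4H-chromen-4-one
Conditions: MeI, CaCO3, MeCN/H2O (9:1), 45 °C
Reagents that add atoms: water, O
Why: alkylative hydrolysis of the dithioketal (S-methylation, then hydrolysis of the thionium ion) under buffered, non-basic conditions, so the flavanone should not racemise at C2 by ring opening to the chalcone.

Step 10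
Reactants: 12 (2S)-7-(benzyloxy)-2-[3,4-bis(benzyloxy)phenyl]-2,3-dihydro-4H-chromen-4-one
Product: 13 (2S)-7-(benzyloxy)-2-[3,4-bis(benzyloxy)phenyl]-2H-chromen-4-yl trifluoromethanesulfonate
Conditions: Tf2O, 2,6-di-tert-butyl-4-methylpyridine, CH2Cl2, −20 → 0 °C; kept cold and dark
Reagents that add atoms: trifluoromethanesulfonic anhydride, O=S(=O)(OS(=O)(=O)C(F)(F)F)C(F)(F)F
Why: enol triflate formation by O-triflation of the electron-rich aryl ketone and loss of H-3 to the hindered pyridine base, which avoids a free enolate and hence E1cB opening of ring C.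

Step 11
Reactants: 10 (2S)-7-(benzyloxy)-2-[3,4-bis(benzyloxy)phenyl]-6-bromo-2,3-dihydrospiro[chromene-4,2'-[1,3]dithiane]
Product: 14 (2S)-7-(benzyloxy)-2-[3,4-bis(benzyloxy)phenyl]-6-(4,4,5,5-tetramethyl-1,3,2-dioxaborolan-2-yl)-2,3-dihydrospiro[chromene-4,2'-[1,3]dithiane]
Conditions: n-BuLi (1.1 equiv), THF, −78 °C; then 2-isopropoxy-4,4,5,5-tetramethyl-1,3,2-dioxaborolane, −78 °C → rt
Reagents that add atoms: 2-isopropoxy-4,4,5,5-tetramethyl-1,3,2-dioxaborolane, CC(C)OB1OC(C)(C)C(C)(C)O1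
Why: bromine–lithium exchange and electrophilic borylation of the aryllithium place boron exactly at C6, the future interflavan position of the lower unit.

Step 12
Reactants: 13 (2S)-7-(benzyloxy)-2-[3,4-bis(benzyloxy)phenyl]-2H-chromen-4-yl trifluoromethanesulfonate; 14 (2S)-7-(benzyloxy)-2-[3,4-bis(benzyloxy)phenyl]-6-(4,4,5,5-tetramethyl-1,3,2-dioxaborolan-2-yl)-2,3-dihydrospiro[chromene-4,2'-[1,3]dithiane]
Product: 15 (2S)-7-(benzyloxy)-2-[3,4-bis(benzyloxy)phenyl]-6-{(2S)-7-(benzyloxy)-2-[3,4-bis(benzyloxy)phenyl]-2H-chromen-4-yl}-2,3-dihydrospiro[chromene-4,2'-[1,3]dithiane]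
Conditions: Pd(OAc)2 (5 mol %), SPhos (10 mol %), K3PO4, THF/H2O, 40 °C, dark
Reagents that add atoms: none
Why: Suzuki–Miyaura coupling of an alkenyl triflate with an arylboronate forms the C4–C6 interflavan bond regiospecifically; the lower unit is still a base-stable dithioketal, and the mild temperature limits electrocyclic opening of the 2H-chromene that would scramble C2.

Step 13
Reactants: 15 (2S)-7-(benzyloxy)-2-[3,4-bis(benzyloxy)phenyl]-6-{(2S)-7-(benzyloxy)-2-[3,4-bis(benzyloxy)phenyl]-2H-chromen-4-yl}-2,3-dihydrospiro[chromene-4,2'-[1,3]dithiane]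
Product: 16 (2S)-7-(benzyloxy)-2-[3,4-bis(benzyloxy)phenyl]-6-{(2S)-7-(benzyloxy)-2-[3,4-bis(benzyloxy)phenyl]-2H-chromen-4-yl}-2,3-dihydro-4H-chromen-4-one
Conditions: MeI, CaCO3, MeCN/H2O (9:1), 45 °C, dark
Reagents that add atoms: water, O
Why: the same buffered alkylative dithioketal hydrolysis as in step 9 unmasks the lower C4 ketone and removes all sulfur before the oxidation, without acid that would ionise the 2H-chromene.

Step 14
Reactants: 16 (2S)-7-(benzyloxy)-2-[3,4-bis(benzyloxy)phenyl]-6-{(2S)-7-(benzyloxy)-2-[3,4-bis(benzyloxy)phenyl]-2H-chromen-4-yl}-2,3-dihydro-4H-chromen-4-one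
Product: 19 hexa-O-benzyl epoxy ketol (upper 3,4-epoxide anti to its C2 aryl group; lower trans-3-hydroxyflavan-4-one), via silyl enol ether 17 (not isolated), via bis-epoxide 18 (not isolated)
Conditions: TMSOTf, Et3N, CH2Cl2, 0 °C; then DMDO (acetone solution, 2.5 equiv), −40 → −10 °C; then Bu4NF, THF, −20 °C; used crude
Reagents that add atoms: dimethyldioxirane, CC1(C)OO1
Why: one neutral oxidant performs a Rubottom oxidation of the lower silyl enol ether and an epoxidation of the electron-rich upper C3=C4 bond, each from the face opposite the neighbouring C2 aryl group (upper 3-oxygen β, lower 3-hydroxyl trans), and fluoride collapses the silyloxy-oxirane to the ketol without acid that would open the upper epoxide.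

Step 15
Reactants: 19 hexa-O-benzyl epoxy ketol (upper 3,4-epoxide anti to its C2 aryl group; lower trans-3-hydroxyflavan-4-one)
Product: 20 (2R,3R)-2-(3,4-dihydroxyphenyl)-6-[(2R,3S,4S)-2-(3,4-dihydroxyphenyl)-3,7-dihydroxy-3,4-dihydro-2H-chromen-4-yl]-3,7-dihydroxy-2,3-dihydro-4H-chromen-4-one (fisetinidol-(4β→6)-fustin)
Conditions: H2 (1 atm), 10% Pd/C, NaHCO3 (solid), EtOAc/THF, 0 °C → rt
Reagents that add atoms: none
Why: heterogeneous hydrogenolysis on palladium should cleave the six benzyl ethers and the benzylic C4–O bond of the oxirane with inversion (hydrogen delivered anti to the oxirane oxygen, as known for 1-arylcycloalkene oxides on Pd), which puts H-4 trans and the 4-aryl group cis to the 3-hydroxyl, while the deactivated aryl ketone and the C2–O1 bonds should survive the neutral conditions.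

Step 16
Reactants: 20 (2R,3R)-2-(3,4-dihydroxyphenyl)-6-[(2R,3S,4S)-2-(3,4-dihydroxyphenyl)-3,7-dihydroxy-3,4-dihydro-2H-chromen-4-yl]-3,7-dihydroxy-2,3-dihydro-4H-chromen-4-one
Product: 21 (2R,3S,4R)-2-(3,4-dihydroxyphenyl)-6-[(2R,3S,4S)-2-(3,4-dihydroxyphenyl)-3,7-dihydroxy-3,4-dihydro-2H-chromen-4-yl]-3,4-dihydro-2H-chromene-3,4,7-triol (CNP0280090.2)
Conditions: NaBH4, MeOH, 0 °C; work-up at pH 6 under N2
Reagents that add atoms: none
Why: NaBH4 reduction of a 2,3-trans-dihydroflavonol carbonyl, where axial hydride delivery should give the equatorial 4-hydroxyl trans to the 3-hydroxyl (2,3-trans-3,4-trans, 4R), the established outcome for fustin-type ketones; the acid-labile diol is kept near neutral.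

**Compound list**

1 | 1-[3,4-bis(benzyloxy)phenyl]ethan-1-one | CC(=O)c1ccc(OCc2ccccc2)c(OCc2ccccc2)c1 | starting material
2 | 2-bromo-1-[3,4-bis(benzyloxy)phenyl]ethan-1-one | BrCC(=O)c1ccc(OCc2ccccc2)c(OCc2ccccc2)c1 | intermediate
3 | (R)-1-[3,4-bis(benzyloxy)phenyl]-2-bromoethan-1-ol | O[C@H](c1ccc(OCc2ccccc2)c(OCc2ccccc2)c1)CBr | intermediate
4 | (R)-2-[3,4-bis(benzyloxy)phenyl]oxirane | O1[C@H](c2ccc(OCc3ccccc3)c(OCc3ccccc3)c2)C1 | intermediate
5 | 2-fluoro-4-hydroxybenzaldehyde | O=Cc1ccc(O)cc1F | starting material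
6 | 5-bromo-2-fluoro-4-hydroxybenzaldehyde | O=Cc1cc(Br)c(O)cc1F | intermediate
7 | 4-(benzyloxy)-5-bromo-2-fluorobenzaldehyde | O=Cc1cc(Br)c(OCc2ccccc2)cc1F | intermediate
8 | 2-[4-(benzyloxy)-5-bromo-2-fluorophenyl]-1,3-dithiane | Fc1cc(OCc2ccccc2)c(Br)cc1C1SCCCS1 | intermediate
9 | lithium (S)-1-[3,4-bis(benzyloxy)phenyl]-2-{2-[4-(benzyloxy)-5-bromo-2-fluorophenyl]-1,3-dithian-2-yl}ethan-1-olate | [Li+].[O-][C@H](c1ccc(OCc2ccccc2)c(OCc2ccccc2)c1)CC1(SCCCS1)c1cc(Br)c(OCc2ccccc2)cc1F | intermediate (not isolated)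
10 | (2S)-7-(benzyloxy)-2-[3,4-bis(benzyloxy)phenyl]-6-bromo-2,3-dihydrospiro[chromene-4,2'-[1,3]dithiane] | C(c1ccccc1)Oc1c(Br)cc2c(c1)O[C@H](c1ccc(OCc3ccccc3)c(OCc3ccccc3)c1)CC23SCCCS3 | intermediate
11 | (2S)-7-(benzyloxy)-2-[3,4-bis(benzyloxy)phenyl]-2,3-dihydrospiro[chromene-4,2'-[1,3]dithiane] | C(c1ccccc1)Oc1ccc2c(c1)O[C@H](c1ccc(OCc3ccccc3)c(OCc3ccccc3)c1)CC23SCCCS3 | intermediate
12 | (2S)-7-(benzyloxy)-2-[3,4-bis(benzyloxy)phenyl]-2,3-dihydro-4H-chromen-4-one | C(c1ccccc1)Oc1ccc2c(c1)O[C@H](c1ccc(OCc3ccccc3)c(OCc3ccccc3)c1)CC2=O | intermediate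
13 | (2S)-7-(benzyloxy)-2-[3,4-bis(benzyloxy)phenyl]-2H-chromen-4-yl trifluoromethanesulfonate | C(c1ccccc1)Oc1ccc2c(c1)O[C@H](c1ccc(OCc3ccccc3)c(OCc3ccccc3)c1)C=C2OS(=O)(=O)C(F)(F)F | intermediate
14 | (2S)-7-(benzyloxy)-2-[3,4-bis(benzyloxy)phenyl]-6-(4,4,5,5-tetramethyl-1,3,2-dioxaborolan-2-yl)-2,3-dihydrospiro[chromene-4,2'-[1,3]dithiane] | C(c1ccccc1)Oc1c(B3OC(C)(C)C(C)(C)O3)cc2c(c1)O[C@H](c1ccc(OCc3ccccc3)c(OCc3ccccc3)c1)CC23SCCCS3 | intermediate
15 | (2S)-7-(benzyloxy)-2-[3,4-bis(benzyloxy)phenyl]-6-{(2S)-7-(benzyloxy)-2-[3,4-bis(benzyloxy)phenyl]-2H-chromen-4-yl}-2,3-dihydrospiro[chromene-4,2'-[1,3]dithiane] | C(c1ccccc1)Oc1ccc2c(c1)O[C@H](c1ccc(OCc3ccccc3)c(OCc3ccccc3)c1)C=C2c1cc2c(cc1OCc1ccccc1)O[C@H](c1ccc(OCc3ccccc3)c(OCc3ccccc3)c1)CC23SCCCS3 | intermediate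
16 | (2S)-7-(benzyloxy)-2-[3,4-bis(benzyloxy)phenyl]-6-{(2S)-7-(benzyloxy)-2-[3,4-bis(benzyloxy)phenyl]-2H-chromen-4-yl}-2,3-dihydro-4H-chromen-4-one | C(c1ccccc1)Oc1ccc2c(c1)O[C@H](c1ccc(OCc3ccccc3)c(OCc3ccccc3)c1)C=C2c1cc2c(cc1OCc1ccccc1)O[C@H](c1ccc(OCc3ccccc3)c(OCc3ccccc3)c1)CC2=O | intermediate
17 | silyl enol ether of 16: (2S)-7-(benzyloxy)-2-[3,4-bis(benzyloxy)phenyl]-6-{(2S)-7-(benzyloxy)-2-[3,4-bis(benzyloxy)phenyl]-2H-chromen-4-yl}-4-(trimethylsilyloxy)-2H-chromene | C(c1ccccc1)Oc1ccc2c(c1)O[C@H](c1ccc(OCc3ccccc3)c(OCc3ccccc3)c1)C=C2c1cc2c(cc1OCc1ccccc1)O[C@H](c1ccc(OCc3ccccc3)c(OCc3ccccc3)c1)C=C2O[Si](C)(C)C | intermediate (not isolated)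
18 | bis-epoxide of 17: upper 3,4-epoxy-4-arylflavan and lower 3,4-epoxy-4-(trimethylsilyloxy)flavan, each oxirane oxygen on the face opposite the C2 aryl group | C(c1ccccc1)Oc1ccc2c(c1)O[C@H](c1ccc(OCc3ccccc3)c(OCc3ccccc3)c1)[C@H]3O[C@@]23c1cc2c(cc1OCc1ccccc1)O[C@H](c1ccc(OCc3ccccc3)c(OCc3ccccc3)c1)[C@H]3O[C@@]23O[Si](C)(C)C | intermediate (not isolated)
19 | hexa-O-benzyl epoxy ketol: (2R,3R)-7-(benzyloxy)-2-[3,4-bis(benzyloxy)phenyl]-3-hydroxy-2,3-dihydro-4H-chromen-4-one carrying at C6 the C4 of a (2R,3R)-7-(benzyloxy)-2-[3,4-bis(benzyloxy)phenyl]-3,4-epoxyflavan whose oxirane oxygen is trans to its C2 aryl group | C(c1ccccc1)Oc1ccc2c(c1)O[C@H](c1ccc(OCc3ccccc3)c(OCc3ccccc3)c1)[C@H]3O[C@@]23c1cc2c(cc1OCc1ccccc1)O[C@H](c1ccc(OCc3ccccc3)c(OCc3ccccc3)c1)[C@@H](O)C2=O | intermediate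
20 | (2R,3R)-2-(3,4-dihydroxyphenyl)-6-[(2R,3S,4S)-2-(3,4-dihydroxyphenyl)-3,7-dihydroxy-3,4-dihydro-2H-chromen-4-yl]-3,7-dihydroxy-2,3-dihydro-4H-chromen-4-one (fisetinidol-(4β→6)-fustin) | Oc1ccc2c(c1)O[C@H](c1ccc(O)c(O)c1)[C@@H](O)[C@H]2c1cc2c(cc1O)O[C@H](c1ccc(O)c(O)c1)[C@@H](O)C2=O | intermediate
21 | (2R,3S,4R)-2-(3,4-dihydroxyphenyl)-6-[(2R,3S,4S)-2-(3,4-dihydroxyphenyl)-3,7-dihydroxy-3,4-dihydro-2H-chromen-4-yl]-3,4-dihydro-2H-chromene-3,4,7-triol (fisetinidol-(4β→6)-leucofisetinidin, CNP0280090.2) | Oc1ccc2c(c1)O[C@H](c1ccc(O)c(O)c1)[C@@H](O)[C@H]2c1cc2c(cc1O)O[C@H](c1ccc(O)c(O)c1)[C@@H](O)[C@@H]2O | target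

**Step count and risks**

Total steps: 16. Longest linear sequence: 12 steps (5 → 21 through steps 4–10 and 12–16; the branch from 1 through steps 1–3 and 7–10, 12–16 is equally long).

Steps most likely to fail:

Step 7 (proposed new method). The amide base may metalate ring A next to fluorine instead of the dithiane C–H, the anion may attack the benzylic epoxide carbon, or the lithium alkoxide may displace the unactivated fluoride too slowly. The fallback uses known chemistry and a different activation mode for the ring closure. It sets out from 8 and 4: the lithiation and epoxide opening are stopped by aqueous NH4Cl once the C3–C4 bond is made, giving (S)-1-[3,4-bis(benzyloxy)phenyl]-2-{2-[4-(benzyloxy)-5-bromo-2-fluorophenyl]-1,3-dithian-2-yl}ethan-1-ol F1. MeI/CaCO3 in aqueous MeCN unmasks the ketone to give (S)-1-[4-(benzyloxy)-5-bromo-2-fluorophenyl]-3-[3,4-bis(benzyloxy)phenyl]-3-hydroxypropan-1-one F2, in which the fluorine is now ortho to a carbonyl group. Cs2CO3 in MeCN at rt should then close ring C by a carbonyl-activated SNAr to give (2S)-7-(benzyloxy)-2-[3,4-bis(benzyloxy)phenyl]-6-bromo-2,3-dihydro-4H-chromen-4-one F3, though retro-aldol cleavage and base-induced ring opening of the flavanone could erode the configuration at C2 under these conditions. Re-thioketalisation of F3 (propane-1,3-dithiol, BF3·OEt2) returns to the route at 10.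

Step 15. The doubly benzylic oxirane may ionise before hydrogen is delivered, leading to a hydride shift to a flavan-3-one or to hydrogen delivery with retention, and so to loss of the 3,4-cis relationship; the lower ketone may also be over-reduced. The fallback is the biomimetic cationic dimerisation. It sets out from 12: TMSOTf/Et3N gives (2S)-7-(benzyloxy)-2-[3,4-bis(benzyloxy)phenyl]-4-(trimethylsilyloxy)-2H-chromene F4; OsO4 (cat.)/N-methylmorpholine N-oxide in aqueous acetone gives (2R,3R)-7-(benzyloxy)-2-[3,4-bis(benzyloxy)phenyl]-3-hydroxy-2,3-dihydro-4H-chromen-4-one F5; H2 over Pd/C gives (2R,3R)-fustin F6; NaBH4 gives (2R,3S,4R)-mollisacacidin F7. In dilute aqueous acid at rt the C4 benzylic cation of one molecule of F7 should be captured by C6 of a second molecule (para to O1, ortho to the 7-hydroxyl), the known route to (4→6)-linked leucofisetinidin dimers. The 3,4-cis (4β) isomer is expected to be the minor component and would be separated from its 4α epimer and from oligomers on Sephadex LH-20, coming back to the route at 21.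

Step 10. Ring C may open during triflation (loss of the ring oxygen from the activated β-alkoxy ketone), and the C2 configuration may be lost by reversible electrocyclic opening of the 2H-chromene. The fallback replaces triflation and cross-coupling by a carbonyl addition. It sets out from 10 and 12: bromide 10 is treated with n-BuLi and CeCl3 at −78 °C and then with ketone 12, giving the tertiary carbinol (2S)-7-(benzyloxy)-2-[3,4-bis(benzyloxy)phenyl]-4-{(2S)-7-(benzyloxy)-2-[3,4-bis(benzyloxy)phenyl]-2,3-dihydrospiro[chromene-4,2'-[1,3]dithian]-6-yl}-3,4-dihydro-2H-chromen-4-ol F8 (both C4 epimers, which converge). Dehydration with catalytic pyridinium p-toluenesulfonate over 4 Å molecular sieves should give the 4-aryl-flav-3-ene, coming back to the route at 15.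

**Further compounds**

F1 | step 7 | (S)-1-[3,4-bis(benzyloxy)phenyl]-2-{2-[4-(benzyloxy)-5-bromo-2-fluorophenyl]-1,3-dithian-2-yl}ethan-1-ol | O[C@H](c1ccc(OCc2ccccc2)c(OCc2ccccc2)c1)CC1(SCCCS1)c1cc(Br)c(OCc2ccccc2)cc1F
F2 | step 7 | (S)-1-[4-(benzyloxy)-5-bromo-2-fluorophenyl]-3-[3,4-bis(benzyloxy)phenyl]-3-hydroxypropan-1-one | O[C@H](c1ccc(OCc2ccccc2)c(OCc2ccccc2)c1)CC(=O)c1cc(Br)c(OCc2ccccc2)cc1F
F3 | step 7 | (2S)-7-(benzyloxy)-2-[3,4-bis(benzyloxy)phenyl]-6-bromo-2,3-dihydro-4H-chromen-4-one | C(c1ccccc1)Oc1c(Br)cc2c(c1)O[C@H](c1ccc(OCc3ccccc3)c(OCc3ccccc3)c1)CC2=O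
F4 | step 15 | (2S)-7-(benzyloxy)-2-[3,4-bis(benzyloxy)phenyl]-4-(trimethylsilyloxy)-2H-chromene | C(c1ccccc1)Oc1ccc2c(c1)O[C@H](c1ccc(OCc3ccccc3)c(OCc3ccccc3)c1)C=C2O[Si](C)(C)C
F5 | step 15 | (2R,3R)-7-(benzyloxy)-2-[3,4-bis(benzyloxy)phenyl]-3-hydroxy-2,3-dihydro-4H-chromen-4-one | C(c1ccccc1)Oc1ccc2c(c1)O[C@H](c1ccc(OCc3ccccc3)c(OCc3ccccc3)c1)[C@@H](O)C2=O
F6 | step 15 | (2R,3R)-2-(3,4-dihydroxyphenyl)-3,7-dihydroxy-2,3-dihydro-4H-chromen-4-one (fustin) | Oc1ccc2c(c1)O[C@H](c1ccc(O)c(O)c1)[C@@H](O)C2=O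
F7 | step 15 | (2R,3S,4R)-2-(3,4-dihydroxyphenyl)-3,4-dihydro-2H-chromene-3,4,7-triol (mollisacacidin) | Oc1ccc2c(c1)O[C@H](c1ccc(O)c(O)c1)[C@@H](O)[C@@H]2O
F8 | step 10 | (2S)-7-(benzyloxy)-2-[3,4-bis(benzyloxy)phenyl]-4-{(2S)-7-(benzyloxy)-2-[3,4-bis(benzyloxy)phenyl]-2,3-dihydrospiro[chromene-4,2'-[1,3]dithian]-6-yl}-3,4-dihydro-2H-chromen-4-ol (both C4 epimers) | C(c1ccccc1)Oc1ccc2c(c1)O[C@H](c1ccc(OCc3ccccc3)c(OCc3ccccc3)c1)CC2(O)c1cc2c(cc1OCc1ccccc1)O[C@H](c1ccc(OCc3ccccc3)c(OCc3ccccc3)c1)CC23SCCCS3
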